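Start with the easy step: powder meets solvent. None of the solid substrate is in solution at the start, so c(solid substrate) first drops by what dissolves.

| flask | solid substrate | coupling partner | initiator | remark | time |
|---|---|---|---|---|---|
| Saturday's | 12 mM | 54 mM (in portions, 2) | 0.70 mM | run made earlier; portions every 12 min |  |
| Wednesday's | 27 mM | 54 mM (in portions, 2) | 0.70 mM | run made earlier; portions every 12 min |  |
| Thursday's | 18 mM | 54 mM (in portions, 2) | 1.4 mM | run made earlier; portions every 12 min |  |
| flask | 18 mM | 54.0 mM (in portions, 2) | 0.70 mM | the portions of coupling partner follow each other after 12 min, the first at the start | 40 min |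

- Saturday's (time / min: target / %, starting material / %, solid substrate / %): 2.00: 4, 1, 94; 3.00: 2, 6, 93; 5.00: 5, 4, 91; 8.00: 9, 7, 88; 15.0: 10, 6, 80; 25.0: 18, 5, 76
- Wednesday's (time / min: target / %, starting material / %, solid substrate / %): 1.50: 1, 3, 97; 5.00: 1, 3, 97; 8.00: 1, 2, 92; 12.0: 4, 0, 92; 20.0: 9, 0, 92; 25.0: 6, 1, 88
- Thursday's (time / min: target / %, starting material / %, solid substrate / %): 5.00: 5, 3, 94; 10.0: 7, 5, 90; 15.0: 17, 0, 86; 20.0: 14, 5, 82; 25.0: 18, 4, 77

(readings scatter by 2 percentage points)

- in percentages every species weighs as the solid substrate in it: one ended chains B or side product counts as two
- as a solid, counted per litre of solution: solid substrate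
- what was read earlier has a scatter of 2 percentage points, one standard deviation
- on the list of suspects stand: initiator -> 2 initiating radical; starting material + initiating radical -> capped initiator + first chain carrier; coupling partner + first chain carrier <-> target + second chain carrier; starting material + second chain carrier -> by-product + first chain carrier; 2 second chain carrier -> ended chains A; 2 first chain carrier -> ended chains B; solid substrate <-> starting material; starting material + target -> side product
- at the start none of the solid substrate is in solution
- starting material means what is dissolved; the solid is not counted in it

- concentration of target at 40 min, in mM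
- concentration of starting material at 40 min, in mM
- concentration of solid substrate at 40 min, in mM
- concentration of by-product at 40 min, in mM

Take the first drop from Saturday's starting material readings, which average 0.580 mM, and take that as the level of c(starting material) in the flask.

Now draw the slope. Saturday's and Wednesday's runs carry the flask's initiator charge and bracket its solid charge, so average the solid they lost: 1.80 mM by 8.00 min and 3.06 mM by 25.0 min. After the first drop, these scattered readings give a slope of 0.152 mM min⁻¹. Past what reads as a knee near 8.00 min they give 0.0741 mM min⁻¹, about half the first slope.

No run goes past 25.0 min, so assume that the slope halves once more for the last stretch, giving 0.0371 mM min⁻¹. On that assumption 3.62 mM is lost by 40 min, so I expect c(solid substrate) near 14.4 mM.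

Now count turnovers. Take the solid lost, less what stands dissolved, per initiator charged: this gives 4.34, the turnover count. Saturday's readings at 25.0 min put target at a fraction 0.939 of the solid lost less what stood dissolved, so with that reading I expect c(target) near 2.85 mM. Leave by-product open, since no run read it.

The forecast gives 3.3 mM of target, 0.6 mM of starting material, 13.7 mM of solid substrate and 3.1 mM of by-product, holding that “Each chain cycle gives one target and one by-product”.

The flask gives 2.82 mM of target, 0.729 mM of starting material, 14.2 mM of solid substrate and 1.75 mM of by-product.

    initiator → 2 initiating radical (k = 0.0510 min⁻¹)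
    starting material + initiating radical → capped initiator + first chain carrier (k = 3.70 × 10⁵ M⁻¹ s⁻¹)
    coupling partner + first chain carrier ⇌ target + second chain carrier (K = 0.0950, k = 93000 M⁻¹ min⁻¹)
    starting material + second chain carrier → by-product + first chain carrier (k = 44000 M⁻¹ s⁻¹)
    2 second chain carrier → ended chains A (k = 3.10 × 10⁸ M⁻¹ s⁻¹)
    2 first chain carrier → ended chains B (k = 1.00 × 10⁷ M⁻¹ s⁻¹)
    solid substrate ⇌ starting material, rate k7*(cs7 - [starting material]) while solid is left; crystals form when [starting material] > cs7 (solubility = 0.810 mM, k = 0.560 min⁻¹)
    starting material + target → side product (k = 2.10 M⁻¹ min⁻¹)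

The flask's turnover count at 40 min is 4.37. Carry this to the neighbouring flask, the same recipe left until 1.0 h. Halving the slope again adds 0.529, so reckon 4.90. That neighbour gives 13.5 mM of solid substrate and 0.759 mM of starting material, so its count comes out higher than reckoned, at 5.36.

The earlier runs and the new flask are calculated for an exercise; scatter was added.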